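**Retrosynthetic overview**

1. Numbering (daucane): C1 is the quaternary ring-fusion carbon (C15 methyl); C1–C2–C3–C4 (carbinol, isopropyl)–C5 (ring-fusion CH) is ring A; C6 (acyloxy), C7, C8(methyl)=C9 and C10 complete ring B. α is the face of H5 and isopropyl, β the face of O4 and C15.
2. The strategy rests on ring B carrying oxygen at C6 and an isolated C8(Me)=C9 alkene: C8 and C9 are an alkyne unit set between C7 and C10 of a 1-siloxyvinyl cyclopropane whose three-membered ring is C1–C5–C10. Hence a rhodium (5+2) disconnection of C7–C8 and C9–C10.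
3. Endgame: ester C–O bond last; C6 carbinol from the C6 ketone by C4-OH-directed reduction; C5–H and C9–H by acid protonolysis of the C5=C6 enol ether and of a C9 silyl group that steers the alkyne.
4. Precursor: ring A by ozonolysis/aldol ring contraction of (S)-terpinen-4-ol (C4 unchanged), methyl ketone, CBS reduction, hydroxyl-directed cyclopropanation (sets C1), enol silylation.
5. Ring order: ring A (step 3), cyclopropane C1–C5–C10 (step 7), ring B (step 10).

Key step: step 10

Remark: (S)-terpinen-4-ol is taken as available in high enantiomeric purity.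
Remark: in rhodium (5+2) reactions the allyl terminus is taken to bond first to the less hindered alkyne carbon, so bare propyne would be expected to put its methyl on C9. 1-(Trimethylsilyl)propyne is therefore used; its silicon ends on C9 and is replaced by hydrogen in step 11.

**Route**

Step 1
Reactants: 1 (S)-terpinen-4-ol
Product: 2 (S)-triethyl{[4-methyl-1-(propan-2-yl)cyclohex-3-en-1-yl]oxy}silane
Conditions: Et3SiOTf, 2,6-lutidine, CH2Cl2, −78 to 0 °C
Reagents that add atoms: triethylsilyl trifluoromethanesulfonate, CC[Si](CC)(CC)OS(=O)(=O)C(F)(F)F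
Why: Silyl triflate silylation of a tertiary alcohol leaves the stereocentre untouched and gives an O4 group that does not coordinate zinc in step 7 and shields the β-face in step 11.

Step 2
Reactants: 2 (S)-triethyl{[4-methyl-1-(propan-2-yl)cyclohex-3-en-1-yl]oxy}silane
Product: 4 (S)-6-oxo-3-(propan-2-yl)-3-(triethylsilyloxy)heptanal, via ozonide 3 (not isolated)
Conditions: O3, CH2Cl2, −78 °C; then Me2S, −78 °C to rt
Reagents that add atoms: ozone, [O-][O+]=O
Why: Ozonolysis of the only alkene with reductive work-up gives the 1,6-keto aldehyde without touching the quaternary carbinol centre.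

Step 3
Reactants: 4 (S)-6-oxo-3-(propan-2-yl)-3-(triethylsilyloxy)heptanal
Product: 5 (5R)-2-methyl-5-(propan-2-yl)-5-(triethylsilyloxy)cyclopent-1-ene-1-carbaldehyde
Conditions: piperidine (0.3 equiv), AcOH (0.3 equiv), toluene, 50 °C
Reagents that add atoms: none
Why: Amine-catalysed intramolecular aldol condensation in which the aldehyde enamine carbon (C5) attacks the methyl ketone (C1) and water is lost closes ring A as the tetrasubstituted enal, the moderate temperature being chosen to keep the β-silyloxy group from eliminating.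

Step 4
Reactants: 5 (5R)-2-methyl-5-(propan-2-yl)-5-(triethylsilyloxy)cyclopent-1-ene-1-carbaldehyde; 6 methylmagnesium bromide
Product: 7 1-[(5R)-2-methyl-5-(propan-2-yl)-5-(triethylsilyloxy)cyclopent-1-en-1-yl]ethan-1-ol (both carbinol epimers)
Conditions: MeMgBr, THF, −78 to 0 °C
Reagents that add atoms: methylmagnesium bromide (6), C[Mg]Br
Why: Grignard 1,2-addition to the fully β-substituted enal installs C7, and the carbinol configuration is left open because steps 5 and 6 reset it.

Step 5
Reactants: 7 1-[(5R)-2-methyl-5-(propan-2-yl)-5-(triethylsilyloxy)cyclopent-1-en-1-yl]ethan-1-ol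
Product: 8 1-[(5R)-2-methyl-5-(propan-2-yl)-5-(triethylsilyloxy)cyclopent-1-en-1-yl]ethan-1-one
Conditions: Dess–Martin periodinane, NaHCO3, CH2Cl2, rt
Reagents that add atoms: none
Why: Periodinane oxidation converges both allylic alcohol epimers on the enone under neutral conditions that spare the silyl ether.

Step 6
Reactants: 8 1-[(5R)-2-methyl-5-(propan-2-yl)-5-(triethylsilyloxy)cyclopent-1-en-1-yl]ethan-1-one
Product: 9 (1R)-1-[(5R)-2-methyl-5-(propan-2-yl)-5-(triethylsilyloxy)cyclopent-1-en-1-yl]ethan-1-ol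
Conditions: (S)-1-methyl-3,3-diphenyltetrahydro-1H,3H-pyrrolo[1,2-c][1,3,2]oxazaborole (0.2 equiv), BH3·SMe2, THF, −30 °C
Reagents that add atoms: none
Why: Corey–Bakshi–Shibata reduction in which the (S)-oxazaborolidine binds the ketone on the lone pair next to the small methyl group and delivers hydride under reagent control to give the (R)-carbinol, the cyclopentenyl group acting as the large substituent.

Step 7
Reactants: 9 (1R)-1-[(5R)-2-methyl-5-(propan-2-yl)-5-(triethylsilyloxy)cyclopent-1-en-1-yl]ethan-1-ol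
Product: 10 (1R)-1-[(1S,2R,5R)-5-methyl-2-(propan-2-yl)-2-(triethylsilyloxy)bicyclo[3.1.0]hexan-1-yl]ethan-1-ol
Conditions: Et2Zn, CH2I2, CH2Cl2, −10 °C to rt
Reagents that add atoms: diiodomethane, ICI
Why: Hydroxyl-directed Simmons–Smith cyclopropanation (Furukawa conditions) in which the zinc alkoxide of the (R)-carbinol should deliver the methylene to the alkene face on which its C–O bond sits when the carbinol hydrogen eclipses the double bond (allylic 1,3-strain to the C15 methyl minimised), which is the α-face anti to the non-coordinating silyloxy group, so that C1 and C5 are set together with C10 cis to the isopropyl group.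

Step 8
Reactants: 10 (1R)-1-[(1S,2R,5R)-5-methyl-2-(propan-2-yl)-2-(triethylsilyloxy)bicyclo[3.1.0]hexan-1-yl]ethan-1-ol
Product: 11 1-[(1R,2R,5R)-5-methyl-2-(propan-2-yl)-2-(triethylsilyloxy)bicyclo[3.1.0]hexan-1-yl]ethan-1-one
Conditions: Dess–Martin periodinane, NaHCO3, CH2Cl2, rt
Reagents that add atoms: none
Why: Periodinane oxidation of the cyclopropyl carbinol removes the auxiliary carbinol centre and gives the methyl ketone without opening the cyclopropane.

Step 9
Reactants: 11 1-[(1R,2R,5R)-5-methyl-2-(propan-2-yl)-2-(triethylsilyloxy)bicyclo[3.1.0]hexan-1-yl]ethan-1-one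
Product: 12 (1S,2R,5R)-1-[1-(tert-butyldimethylsilyloxy)ethenyl]-5-methyl-2-(propan-2-yl)-2-(triethylsilyloxy)bicyclo[3.1.0]hexane
Conditions: tBuMe2SiOTf, Et3N, CH2Cl2, 0 °C
Reagents that add atoms: tert-butyldimethylsilyl trifluoromethanesulfonate, CC(C)(C)[Si](C)(C)OS(=O)(=O)C(F)(F)F
Why: Soft enol silylation with silyl triflate and amine gives one enol ether only, because C5 is quaternary and the methyl group is the sole enolisable position.

Step 10
Reactants: 12 (1S,2R,5R)-1-[1-(tert-butyldimethylsilyloxy)ethenyl]-5-methyl-2-(propan-2-yl)-2-(triethylsilyloxy)bicyclo[3.1.0]hexane; 13 1-(trimethylsilyl)propyne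
Product: 14 (1R,4R)-6-(tert-butyldimethylsilyloxy)-4-(triethylsilyloxy)-9-(trimethylsilyl)dauca-5,8-diene
Conditions: [Rh(CO)2Cl]2 (5 mol %), 13 (3 equiv), ClCH2CH2Cl, 80 °C
Reagents that add atoms: none
Why: Proposed new method: [Rh(CO)2Cl]2 (monovalent rhodium) is expected to bind the enol ether alkene, insert into the cyclopropane bond C5–C10 to give a trivalent rhodium metallacycle (σ-alkyl at C10, allyl over C5–C6–C7), couple the allyl terminus C7 with the methyl-bearing alkyne carbon (C7–C8) and reductively eliminate C9–C10; the closest known reaction type is the intermolecular rhodium-catalysed (5+2) cycloaddition of oxygen-substituted vinylcyclopropanes with alkynes, extended here to a ring-fused cyclopropane with two quaternary carbons. Ring B (C1, C5, C6, C7, C8, C9, C10) is closed by a two-bond union of two fragments, not by cyclisation of a chain, and the C5=C6 silyl enol ether stores the C6 ketone. No stereocentre is created, and C1 and C4 keep their configuration because only C5–C10 is broken. Opening of C5–C10 and not C1–C5 is secured by the primary against tertiary alkyl–rhodium bond that results and by the C15 methyl on C1, and the C10–rhodium alkyl has no β-hydrogen (C1 is quaternary), which should give the hindered metallacycle time to capture the alkyne. The orientation of the alkyne is secured by the trimethylsilyl group, whose carbon should stay on rhodium, away from the forming C7–C8 bond, so that silicon ends on C9 and methyl on C8. The reactive s-cis rotamer, with the enol oxygen and not the methylene turned towards C4, should be the favoured one.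

Step 11
Reactants: 14 (1R,4R)-6-(tert-butyldimethylsilyloxy)-4-(triethylsilyloxy)-9-(trimethylsilyl)dauca-5,8-diene
Product: 16 (1R,4R,5R)-4-(triethylsilyloxy)dauc-8-en-6-one (trans-fused), via silyl ketone 15 (not isolated)
Conditions: CF3CO2H (5 equiv), CH2Cl2, −40 to 0 °C; then aq NaHCO3
Reagents that add atoms: none
Why: Two known electrophilic substitutions by proton are run in one flask, protonolysis of the silyl enol ether at C5 and then ipso-protodesilylation of the vinylsilane through the tertiary β-silyl cation at C8, and the proton should reach C5 on the α-face because the β-face is covered by the triethylsilyloxy group on C4 and the C15 methyl, the trans-fused ketone so formed (C6 cis to O4, trans to isopropyl) being also the more stable epimer, while the departing silicon fixes the alkene at C8=C9.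

Step 12
Reactants: 16 (1R,4R,5R)-4-(triethylsilyloxy)dauc-8-en-6-one
Product: 17 (1R,4R,5R)-4-hydroxydauc-8-en-6-one
Conditions: HF·pyridine, pyridine, THF, 0 °C to rt
Reagents that add atoms: none
Why: Buffered fluoride cleavage of the tertiary silyl ether is weakly acidic and non-basic, so the β-hydroxy ketone is not exposed to retro-aldol cleavage, β-elimination or a base-induced shift of the C8=C9 alkene into conjugation.

Step 13
Reactants: 17 (1R,4R,5R)-4-hydroxydauc-8-en-6-one
Product: 18 (1R,4R,5S,6S)-dauc-8-ene-4,6-diol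
Conditions: Me4NBH(OAc)3, MeCN/AcOH, −30 to 0 °C
Reagents that add atoms: none
Why: Evans–Saksena reduction in which exchange of an acetate on boron for the C4 hydroxyl gives an alkoxyborohydride that delivers hydride to C6 inside a six-membered transition state from the β-face on which O4 lies (C6 is cis to O4 on ring A in the trans-fused ketone), which sets C6 with its hydroxyl α, anti to the C4 hydroxyl and cis to H5.

Step 14
Reactants: 19 (E)-4-hydroxycinnamic acid (p-coumaric acid)
Product: 21 (E)-3-[4-(tert-butyldimethylsilyloxy)phenyl]prop-2-enoic acid, via bis-silyl coumarate 20 (not isolated)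
Conditions: tBuMe2SiCl, imidazole, DMF, rt; then K2CO3 (cat.), MeOH/H2O, rt
Reagents that add atoms: tert-butyldimethylsilyl chloride, CC(C)(C)[Si](C)(C)Cl
Why: Silylation of both hydroxyl groups followed by selective solvolysis of the labile silyl ester leaves only the phenol protected.

Step 15
Reactants: 18 (1R,4R,5S,6S)-dauc-8-ene-4,6-diol; 21 (E)-3-[4-(tert-butyldimethylsilyloxy)phenyl]prop-2-enoic acid
Product: 22 (1R,4R,5S,6S)-4-hydroxydauc-8-en-6-yl (E)-3-[4-(tert-butyldimethylsilyloxy)phenyl]prop-2-enoate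
Conditions: N,N'-dicyclohexylcarbodiimide, 4-(dimethylamino)pyridine, CH2Cl2, rt
Reagents that add atoms: none
Why: Steglich esterification acylates only the secondary C6 hydroxyl, the tertiary C4 hydroxyl being inert, and changes no stereocentre.

Step 16
Reactants: 22 (1R,4R,5S,6S)-4-hydroxydauc-8-en-6-yl (E)-3-[4-(tert-butyldimethylsilyloxy)phenyl]prop-2-enoate
Product: 23 (1R,4R,5S,6S)-4-hydroxydauc-8-en-6-yl (E)-3-(4-hydroxyphenyl)prop-2-enoate (target)
Conditions: Bu4NF, AcOH, THF, 0 °C
Reagents that add atoms: none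
Why: Fluoride cleavage of the aryl silyl ether, buffered with acetic acid, frees the phenol without touching the cinnamate ester, the tertiary alcohol or the alkenes.

**Compound list**

1 | (S)-terpinen-4-ol | CC1=CC[C@](O)(C(C)C)CC1 | starting material
2 | (S)-triethyl{[4-methyl-1-(propan-2-yl)cyclohex-3-en-1-yl]oxy}silane | CC1=CC[C@](O[Si](CC)(CC)CC)(C(C)C)CC1 | intermediate
3 | ozonide (1,2,4-trioxolane) of 2, mixture at the trioxolane carbons, not isolated | CC12CC[C@@](O[Si](CC)(CC)CC)(C(C)C)CC(OO1)O2 | intermediate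
4 | (S)-6-oxo-3-(propan-2-yl)-3-(triethylsilyloxy)heptanal | O=CC[C@](O[Si](CC)(CC)CC)(C(C)C)CCC(C)=O | intermediate
5 | (5R)-2-methyl-5-(propan-2-yl)-5-(triethylsilyloxy)cyclopent-1-ene-1-carbaldehyde | O=CC1=C(C)CC[C@@]1(O[Si](CC)(CC)CC)C(C)C | intermediate
6 | methylmagnesium bromide | C[Mg]Br | starting material
7 | 1-[(5R)-2-methyl-5-(propan-2-yl)-5-(triethylsilyloxy)cyclopent-1-en-1-yl]ethan-1-ol, both carbinol epimers | CC(O)C1=C(C)CC[C@@]1(O[Si](CC)(CC)CC)C(C)C | intermediate
8 | 1-[(5R)-2-methyl-5-(propan-2-yl)-5-(triethylsilyloxy)cyclopent-1-en-1-yl]ethan-1-one | CC(=O)C1=C(C)CC[C@@]1(O[Si](CC)(CC)CC)C(C)C | intermediate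
9 | (1R)-1-[(5R)-2-methyl-5-(propan-2-yl)-5-(triethylsilyloxy)cyclopent-1-en-1-yl]ethan-1-ol | C[C@@H](O)C1=C(C)CC[C@@]1(O[Si](CC)(CC)CC)C(C)C | intermediate
10 | (1R)-1-[(1S,2R,5R)-5-methyl-2-(propan-2-yl)-2-(triethylsilyloxy)bicyclo[3.1.0]hexan-1-yl]ethan-1-ol (cyclopropane CH2 anti to the silyloxy group) | C[C@@H](O)[C@]12C[C@@]1(C)CC[C@@]2(O[Si](CC)(CC)CC)C(C)C | intermediate
11 | 1-[(1R,2R,5R)-5-methyl-2-(propan-2-yl)-2-(triethylsilyloxy)bicyclo[3.1.0]hexan-1-yl]ethan-1-one | CC(=O)[C@]12C[C@@]1(C)CC[C@@]2(O[Si](CC)(CC)CC)C(C)C | intermediate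
12 | (1S,2R,5R)-1-[1-(tert-butyldimethylsilyloxy)ethenyl]-5-methyl-2-(propan-2-yl)-2-(triethylsilyloxy)bicyclo[3.1.0]hexane | C=C(O[Si](C)(C)C(C)(C)C)[C@]12C[C@@]1(C)CC[C@@]2(O[Si](CC)(CC)CC)C(C)C | intermediate
13 | 1-(trimethylsilyl)propyne | CC#C[Si](C)(C)C | starting material
14 | (1R,4R)-6-(tert-butyldimethylsilyloxy)-4-(triethylsilyloxy)-9-(trimethylsilyl)dauca-5,8-diene | CC1=C([Si](C)(C)C)C[C@@]2(C)CC[C@@](O[Si](CC)(CC)CC)(C(C)C)C2=C(O[Si](C)(C)C(C)(C)C)C1 | intermediate
15 | (1R,4R,5R)-4-(triethylsilyloxy)-9-(trimethylsilyl)dauc-8-en-6-one (trans-fused), not isolated | CC1=C([Si](C)(C)C)C[C@@]2(C)CC[C@@](O[Si](CC)(CC)CC)(C(C)C)[C@@H]2C(=O)C1 | intermediate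
16 | (1R,4R,5R)-4-(triethylsilyloxy)dauc-8-en-6-one (trans-fused) | CC1=CC[C@@]2(C)CC[C@@](O[Si](CC)(CC)CC)(C(C)C)[C@@H]2C(=O)C1 | intermediate
17 | (1R,4R,5R)-4-hydroxydauc-8-en-6-one | CC1=CC[C@@]2(C)CC[C@@](O)(C(C)C)[C@@H]2C(=O)C1 | intermediate
18 | (1R,4R,5S,6S)-dauc-8-ene-4,6-diol | CC1=CC[C@@]2(C)CC[C@@](O)(C(C)C)[C@@H]2[C@@H](O)C1 | intermediate
19 | (E)-4-hydroxycinnamic acid | OC(=O)/C=C/c1ccc(O)cc1 | starting material
20 | tert-butyldimethylsilyl (E)-3-[4-(tert-butyldimethylsilyloxy)phenyl]prop-2-enoate, not isolated | CC(C)(C)[Si](C)(C)OC(=O)/C=C/c1ccc(O[Si](C)(C)C(C)(C)C)cc1 | intermediate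
21 | (E)-3-[4-(tert-butyldimethylsilyloxy)phenyl]prop-2-enoic acid | OC(=O)/C=C/c1ccc(O[Si](C)(C)C(C)(C)C)cc1 | intermediate
22 | (1R,4R,5S,6S)-4-hydroxydauc-8-en-6-yl (E)-3-[4-(tert-butyldimethylsilyloxy)phenyl]prop-2-enoate | CC1=CC[C@@]2(C)CC[C@@](O)(C(C)C)[C@@H]2[C@@H](OC(=O)/C=C/c2ccc(O[Si](C)(C)C(C)(C)C)cc2)C1 | intermediate
23 | (1R,4R,5S,6S)-4-hydroxydauc-8-en-6-yl (E)-3-(4-hydroxyphenyl)prop-2-enoate | CC1=CC[C@@]2(C)CC[C@@](O)(C(C)C)[C@@H]2[C@@H](OC(=O)/C=C/c2ccc(O)cc2)C1 | target

**Step count**

Total steps: 16. Longest linear sequence: 15 steps (steps 1–13, 15 and 16, from (S)-terpinen-4-ol).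

**Steps most likely to fail**

Step 10. The hindered vinylcyclopropane may fail to undergo cyclopropane insertion or alkyne capture, or the alkyne may insert in the opposite orientation. The fallback uses known chemistry, a tandem carbenoid cyclopropanation/divinylcyclopropane (Cope) rearrangement that builds the same ring B enol ether from a four-carbon and a three-carbon unit. It sets out from enone 8 and comes back at ketone 16. Enone 8 is silylated (tBuMe2SiOTf, Et3N) to the siloxydiene tert-butyl({1-[(5R)-2-methyl-5-(propan-2-yl)-5-(triethylsilyloxy)cyclopent-1-en-1-yl]ethenyl}oxy)dimethylsilane F1. Methyl 2-diazobut-3-enoate is decomposed by tetrakis[N-(4-dodecylbenzenesulfonyl)prolinato]dirhodium (divalent rhodium), using the catalyst enantiomer that places the carbenoid on the diene face anti to the C4 silyloxy group. This cyclopropanates the terminal C6=C7 enol ether bond to the cis-divinylcyclopropane methyl 2-(tert-butyldimethylsilyloxy)-1-ethenyl-2-[(5R)-2-methyl-5-(propan-2-yl)-5-(triethylsilyloxy)cyclopent-1-en-1-yl]cyclopropane-1-carboxylate F2. On warming, F2 rearranges (C1–C10 formed, C6–C8 broken) to methyl (1R,4R)-6-(tert-butyldimethylsilyloxy)-4-(triethylsilyloxy)dauca-5,8-dien-14-oate F3, C14 being the carbon on C8. iBu2AlH reduces the ester to (1R,4R)-6-(tert-butyldimethylsilyloxy)-4-(triethylsilyloxy)dauca-5,8-dien-14-ol F4. The allylic alcohol is deoxygenated through its sulfate monoester (SO3·pyridine, then LiAlH4) to (1R,4R)-6-(tert-butyldimethylsilyloxy)-4-(triethylsilyloxy)dauca-5,8-diene F5, and the CF3CO2H protonolysis of step 11 converts F5 into 16.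

Step 11. Facial selectivity in the protonation at C5 may be poor: delivery to the β-face would give the cis ring fusion, and the acid could also start to remove the C4 silyl ether. The fallback sets C5 under thermodynamic control while the silicon on C9 is kept as an anchor for the double bond. It sets out from 14 and comes back at 16. Bu4NF buffered with AcOH (THF, −20 °C) cleaves only the enol ether of 14 and gives the ketone as its C5 epimers, the cis-fused (1R,4R,5S)-4-(triethylsilyloxy)-9-(trimethylsilyl)dauc-8-en-6-one F6 beside 15. 1,8-Diazabicyclo[5.4.0]undec-7-ene in toluene equilibrates F6 to the trans-fused 15. Any double bond shift during this equilibration gives the conjugated (1R,4R,5R)-4-(triethylsilyloxy)-9-(trimethylsilyl)dauc-7-en-6-one F7, which is tolerated: CF3CO2H protodesilylation of 15 (ipso) and of F7 (through the dienol, protonated at C7) both return the C8=C9 alkene of 16.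

Step 7. Facial selectivity of methylene delivery may be poor, through competition between carbinol rotamers or attack on the face anti to the isopropyl group. The fallback replaces substrate control by reagent control. It sets out from enal 5 and comes back at ketone 11. iBu2AlH reduces 5 to the primary allylic alcohol [(5R)-2-methyl-5-(propan-2-yl)-5-(triethylsilyloxy)cyclopent-1-en-1-yl]methanol F8. Asymmetric Simmons–Smith cyclopropanation with Zn(CH2I)2·1,2-dimethoxyethane and (4S,5S)-2-butyl-N,N,N′,N′-tetramethyl-1,3,2-dioxaborolane-4,5-dicarboxamide gives [(1S,2R,5R)-5-methyl-2-(propan-2-yl)-2-(triethylsilyloxy)bicyclo[3.1.0]hexan-1-yl]methanol F9. This ligand enantiomer is predicted, from its known sense with simple allylic alcohols, to deliver the methylene anti to the silyloxy group. Dess–Martin oxidation gives (1R,2R,5R)-5-methyl-2-(propan-2-yl)-2-(triethylsilyloxy)bicyclo[3.1.0]hexane-1-carbaldehyde F10. MeMgBr addition gives 10 together with its carbinol epimer (1S)-1-[(1S,2R,5R)-5-methyl-2-(propan-2-yl)-2-(triethylsilyloxy)bicyclo[3.1.0]hexan-1-yl]ethan-1-ol F11, and Dess–Martin oxidation of the mixture gives 11.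

Further compounds
F1 | step 10 | tert-butyl({1-[(5R)-2-methyl-5-(propan-2-yl)-5-(triethylsilyloxy)cyclopent-1-en-1-yl]ethenyl}oxy)dimethylsilane | C=C(O[Si](C)(C)C(C)(C)C)C1=C(C)CC[C@@]1(O[Si](CC)(CC)CC)C(C)C
F2 | step 10 | methyl 2-(tert-butyldimethylsilyloxy)-1-ethenyl-2-[(5R)-2-methyl-5-(propan-2-yl)-5-(triethylsilyloxy)cyclopent-1-en-1-yl]cyclopropane-1-carboxylate (ethenyl cis to cyclopentenyl) | COC(=O)[C@]1(C=C)C[C@@]1(O[Si](C)(C)C(C)(C)C)C2=C(C)CC[C@@]2(O[Si](CC)(CC)CC)C(C)C
F3 | step 10 | methyl (1R,4R)-6-(tert-butyldimethylsilyloxy)-4-(triethylsilyloxy)dauca-5,8-dien-14-oate | COC(=O)C1=CC[C@@]2(C)CC[C@@](O[Si](CC)(CC)CC)(C(C)C)C2=C(O[Si](C)(C)C(C)(C)C)C1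
F4 | step 10 | (1R,4R)-6-(tert-butyldimethylsilyloxy)-4-(triethylsilyloxy)dauca-5,8-dien-14-ol | OCC1=CC[C@@]2(C)CC[C@@](O[Si](CC)(CC)CC)(C(C)C)C2=C(O[Si](C)(C)C(C)(C)C)C1
F5 | step 10 | (1R,4R)-6-(tert-butyldimethylsilyloxy)-4-(triethylsilyloxy)dauca-5,8-diene | CC1=CC[C@@]2(C)CC[C@@](O[Si](CC)(CC)CC)(C(C)C)C2=C(O[Si](C)(C)C(C)(C)C)C1
F6 | step 11 | (1R,4R,5S)-4-(triethylsilyloxy)-9-(trimethylsilyl)dauc-8-en-6-one (cis-fused) | CC1=C([Si](C)(C)C)C[C@@]2(C)CC[C@@](O[Si](CC)(CC)CC)(C(C)C)[C@H]2C(=O)C1
F7 | step 11 | (1R,4R,5R)-4-(triethylsilyloxy)-9-(trimethylsilyl)dauc-7-en-6-one (trans-fused, both C9 epimers) | CC1=CC(=O)[C@H]2[C@](O[Si](CC)(CC)CC)(C(C)C)CC[C@]2(C)CC1[Si](C)(C)C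
F8 | step 7 | [(5R)-2-methyl-5-(propan-2-yl)-5-(triethylsilyloxy)cyclopent-1-en-1-yl]methanol | OCC1=C(C)CC[C@@]1(O[Si](CC)(CC)CC)C(C)C
F9 | step 7 | [(1S,2R,5R)-5-methyl-2-(propan-2-yl)-2-(triethylsilyloxy)bicyclo[3.1.0]hexan-1-yl]methanol | OC[C@]12C[C@@]1(C)CC[C@@]2(O[Si](CC)(CC)CC)C(C)C
F10 | step 7 | (1R,2R,5R)-5-methyl-2-(propan-2-yl)-2-(triethylsilyloxy)bicyclo[3.1.0]hexane-1-carbaldehyde | O=C[C@]12C[C@@]1(C)CC[C@@]2(O[Si](CC)(CC)CC)C(C)C
F11 | step 7 | (1S)-1-[(1S,2R,5R)-5-methyl-2-(propan-2-yl)-2-(triethylsilyloxy)bicyclo[3.1.0]hexan-1-yl]ethan-1-ol | C[C@H](O)[C@]12C[C@@]1(C)CC[C@@]2(O[Si](CC)(CC)CC)C(C)C
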